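The hardest feature is the fully substituted C3=C4 bond of the maleimide ring. It must carry two different carbon groups (4-hydroxyphenyl on C3, chroman-7-yl-CH2 on C4) next to a doubly activated CH2.
Retrosynthesis: C3=C4 is first saturated to the succinimide. Then all four bonds tying the bridge C2(=O)–N1H–C5(=O) to C3 and C4 are cut at once, leaving the alkyne Ar–C≡C–CH2–Ar', two CO and NH3.
Enabling feature: the OC–NH–CO bridge is symmetric, so both orientations of the unsymmetrical alkyne give the same ring. The aryl/benzyl differentiation is therefore settled at the alkyne stage, with no regiocontrol needed.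
The alkyne is cut at its C(sp)–CH2 bond into a (3S)-7-(chloromethyl)chromanol and 4-(benzyloxy)phenylacetylene. The para-OH of the C3 aryl ring later allows mild re-oxidation through a p-quinone methide.
Forward order: the pyran ring comes first, by oxa-6π closure from methyl 4-formyl-3-hydroxybenzoate, which fixes the CH2 carbon at C7, meta to O1. The chain is joined next and the imide ring is made last.
Stereochemistry: the only stereocentre, C3 (S), comes from (S,S)-Mn(salen) epoxidation of the chromene C3=C4 bond. Hydride then opens the epoxide at C4 and leaves the C3–O bond untouched.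

Key step: step 6

Assumption: the SMILES is taken literally, so the CH2 link sits on C7 of the chroman (meta to O1, para to C4a) and the carbinol carbon C3 is S.

Step 1
Reactants: 1 methyl 4-formyl-3-hydroxybenzoate; 2 2-methylprop-1-en-1-ylmagnesium bromide
Product: 5 methyl 2,2-dimethyl-2H-chromene-7-carboxylate, via allylic alcohol 3 (not isolated), via o-quinone methide 4 (not isolated)
Conditions: 2 (2.2 equiv), THF, −78 → 0 °C; 1 M HCl quench; crude 3, PPTS (5 mol %), toluene, 110 °C, Dean–Stark
Reagents that add atoms: none
Why: Grignard 1,2-addition takes place at the magnesium-chelated aldehyde after the first equivalent has deprotonated the phenol (the ester is spared at low temperature), and acid-catalysed loss of water from the o-hydroxybenzylic allylic alcohol 3 gives o-quinone methide 4, which closes the pyran ring by oxa-6π electrocyclisation, a standard 2,2-dimethylchromene synthesis that leaves no stereocentre.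

Step 2
Reactants: 5 methyl 2,2-dimethyl-2H-chromene-7-carboxylate
Product: 6 methyl (3S,4S)-3,4-epoxy-2,2-dimethylchromane-7-carboxylate
Conditions: (S,S)-Mn(salen)Cl (Jacobsen catalyst, 3 mol %), 4-phenylpyridine N-oxide (0.2 equiv), aq NaOCl (pH 11.3), CH2Cl2, 0 °C
Reagents that add atoms: sodium hypochlorite, [Na+].[O-]Cl
Why: Jacobsen–Katsuki epoxidation, for which 2,2-dimethylchromenes (a cis-alkene conjugated with an arene and flanked by a quaternary carbon) are the best substrate class; the (S,S)-catalyst is the enantiomer that turns such chromenes into (3S,4S)-epoxides by side-on approach to the Mn(V)=O species, and this sets C3.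

Step 3
Reactants: 6 methyl (3S,4S)-3,4-epoxy-2,2-dimethylchromane-7-carboxylate
Product: 7 (3S)-7-(hydroxymethyl)-2,2-dimethylchroman-3-ol
Conditions: LiAlH4 (2 equiv), THF, 0 °C → rt; H2O/aq NaOH work-up
Reagents that add atoms: none
Why: Hydride reduction turns the ester into the benzylic alcohol and opens the epoxide by SN2 attack at the benzylic, less hindered C4 (C3 is neopentyl-like next to CMe2), so the C3–O bond is never broken and the S configuration is retained.

Step 4
Reactants: 7 (3S)-7-(hydroxymethyl)-2,2-dimethylchroman-3-ol
Product: 8 (3S)-7-(chloromethyl)-2,2-dimethylchroman-3-ol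
Conditions: SOCl2 (1.05 equiv), CH2Cl2, 0 °C; aq NaHCO3 work-up
Reagents that add atoms: thionyl chloride, O=S(Cl)Cl
Why: Chlorodehydroxylation with thionyl chloride is much faster at the primary benzylic hydroxyl than at the secondary carbinol shielded by CMe2, and any chlorosulfite formed there should revert to the alcohol on aqueous work-up.

Step 5
Reactants: 8 (3S)-7-(chloromethyl)-2,2-dimethylchroman-3-ol; 9 1-(benzyloxy)-4-ethynylbenzene
Product: 10 (3S)-7-{3-[4-(benzyloxy)phenyl]prop-2-yn-1-yl}-2,2-dimethylchroman-3-ol
Conditions: PdCl2(MeCN)2 (2 mol %), XPhos (6 mol %), Cs2CO3 (1.05 equiv), THF, 65 °C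
Reagents that add atoms: none
Why: Copper-free Sonogashira-type (Heck alkynylation) sp–sp3 coupling of benzyl chlorides with terminal aryl acetylenes is a known reaction type, and about one equivalent of carbonate at moderate temperature is used so that the 1,3-diarylpropyne should not shift to the allene.

Step 6
Reactants: 10 (3S)-7-{3-[4-(benzyloxy)phenyl]prop-2-yn-1-yl}-2,2-dimethylchroman-3-ol
Product: 11 3-[4-(benzyloxy)phenyl]-4-{[(3S)-3-hydroxy-2,2-dimethylchroman-7-yl]methyl}pyrrolidine-2,5-dione (trans on the imide ring; both trans diastereomers)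
Conditions: Fe3(CO)12 (5 mol %), NH3 (ca. 20 equiv), CO (20 bar), THF, 120 °C, autoclave
Reagents that add atoms: carbon monoxide (two equivalents), [C-]#[O+]; ammonia, N
Why: An iron(0) carbonyl fragment binds the C≡C bond of 10 and inserts two CO to give a maleoyl-iron (ferracyclopentenedione) species; NH3 opens one Fe–acyl bond to a primary amide, whose nitrogen attacks the second acyl, and the two N–H hydrogens thus released pass through Fe–H to the former alkyne carbons, so that alkyne + 2 CO + NH3 add up to the succinimide with no co-product. The closest known reaction type is the iron-carbonyl-catalysed double carbonylation of internal alkynes with ammonia or amines to succinimides, a formal (2+1+1+1) annulation already shown on diaryl and on aryl/benzyl acetylenes. The one ring formed, the five-membered imide, closes by 5-exo-trig N-acylation at the metal-bound acyl after both new C–C bonds are in place. The two new stereocentres (imide C3 and C4) should settle as the trans pair through epimerisation of the acidic C3–H in the ammonia medium; they are not controlled relative to the remote carbinol, which does not matter because step 8 erases both. No regioselectivity is needed, since the OC–NH–CO bridge is symmetric and either orientation of the alkyne leads to the same product. The chemoselectivity needed is secured by the substrate: NH3 is too weak a base to shift the propargylic CH2 to an allene, the benzyl ether blocks phenoxide-assisted addition of NH3 to the aryl alkyne, and the hindered C3 carbinol cannot compete with NH3 for the acyl-iron.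

Step 7
Reactants: 11 3-[4-(benzyloxy)phenyl]-4-{[(3S)-3-hydroxy-2,2-dimethylchroman-7-yl]methyl}pyrrolidine-2,5-dione
Product: 12 3-(4-hydroxyphenyl)-4-{[(3S)-3-hydroxy-2,2-dimethylchroman-7-yl]methyl}pyrrolidine-2,5-dione
Conditions: H2 (1 atm), 10% Pd/C, EtOH–EtOAc, rt
Reagents that add atoms: none
Why: Hydrogenolysis of the aryl benzyl ether is carried out while the imide ring is still saturated, so no C=C bond is at risk, and the chroman C–O bonds are not benzylic and should survive.

Step 8
Reactants: 12 3-(4-hydroxyphenyl)-4-{[(3S)-3-hydroxy-2,2-dimethylchroman-7-yl]methyl}pyrrolidine-2,5-dione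
Product: 14 asperimide C, via p-quinone methide 13 (not isolated)
Conditions: DDQ (1.05 equiv), 1,4-dioxane, rt
Reagents that add atoms: none
Why: Quinone dehydrogenation, in which DDQ removes hydride from the para-hydroxybenzylic imide C3–H to give p-quinone methide 13 and loss of the acidic C4–H re-aromatises it to the phenol with the C3=C4 bond in place; this erases both uncontrolled stereocentres, while the chroman CH2 groups, which have no free phenol to assist them, should need heating to react.

Compound list
1 | methyl 4-formyl-3-hydroxybenzoate | COC(=O)c1ccc(C=O)c(O)c1 | starting material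
2 | 2-methylprop-1-en-1-ylmagnesium bromide | CC(C)=C[Mg]Br | starting material
3 | methyl 3-hydroxy-4-(1-hydroxy-3-methylbut-2-en-1-yl)benzoate (racemic; not isolated) | COC(=O)c1ccc(C(O)C=C(C)C)c(O)c1 | intermediate
4 | methyl (4Z)-4-(3-methylbut-2-en-1-ylidene)-3-oxocyclohexa-1,5-diene-1-carboxylate (o-quinone methide; not isolated) | COC(=O)C1=CC(=O)/C(=C\C=C(C)C)C=C1 | intermediate
5 | methyl 2,2-dimethyl-2H-chromene-7-carboxylate | COC(=O)c1ccc2C=CC(C)(C)Oc2c1 | intermediate
6 | methyl (3S,4S)-3,4-epoxy-2,2-dimethylchromane-7-carboxylate | COC(=O)c1ccc2[C@@H]3O[C@@H]3C(C)(C)Oc2c1 | intermediate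
7 | (3S)-7-(hydroxymethyl)-2,2-dimethylchroman-3-ol | CC1(C)Oc2cc(CO)ccc2C[C@@H]1O | intermediate
8 | (3S)-7-(chloromethyl)-2,2-dimethylchroman-3-ol | CC1(C)Oc2cc(CCl)ccc2C[C@@H]1O | intermediate
9 | 1-(benzyloxy)-4-ethynylbenzene | C#Cc1ccc(OCc2ccccc2)cc1 | starting material
10 | (3S)-7-{3-[4-(benzyloxy)phenyl]prop-2-yn-1-yl}-2,2-dimethylchroman-3-ol | CC1(C)Oc2cc(CC#Cc3ccc(OCc4ccccc4)cc3)ccc2C[C@@H]1O | intermediate
11 | 3-[4-(benzyloxy)phenyl]-4-{[(3S)-3-hydroxy-2,2-dimethylchroman-7-yl]methyl}pyrrolidine-2,5-dione (trans imide; mixture at the two imide carbons, left open in the SMILES) | CC1(C)Oc2cc(CC3C(c4ccc(OCc5ccccc5)cc4)C(=O)NC3=O)ccc2C[C@@H]1O | intermediate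
12 | 3-(4-hydroxyphenyl)-4-{[(3S)-3-hydroxy-2,2-dimethylchroman-7-yl]methyl}pyrrolidine-2,5-dione (mixture at the two imide carbons, left open in the SMILES) | CC1(C)Oc2cc(CC3C(c4ccc(O)cc4)C(=O)NC3=O)ccc2C[C@@H]1O | intermediate
13 | 3-{[(3S)-3-hydroxy-2,2-dimethylchroman-7-yl]methyl}-4-(4-oxocyclohexa-2,5-dien-1-ylidene)pyrrolidine-2,5-dione (p-quinone methide; not isolated) | CC1(C)Oc2cc(CC3C(=C4C=CC(=O)C=C4)C(=O)NC3=O)ccc2C[C@@H]1O | intermediate
14 | asperimide C, 3-(4-hydroxyphenyl)-4-{[(3S)-3-hydroxy-2,2-dimethylchroman-7-yl]methyl}-1H-pyrrole-2,5-dione | CC1(C)Oc2cc(CC3=C(c4ccc(O)cc4)C(=O)NC3=O)ccc2C[C@@H]1O | target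

Total step count: 8. Longest linear sequence: 8 (1 → 14); compounds 2 and 9 are bought.

Steps most likely to fail

Step 6 (key step).
- What may go wrong: the reaction may stop after one CO insertion, at the acrylamide stage. An iron hydride may move the triple bond through the doubly activated CH2. Turnover may be slow because the free carbinol binds the metal.
- Fallback: the imide ring is bought instead of built, and the CH2–C4 bond is made by radical conjugate addition. It sets out from chloride 8 and comes back at succinimide 11.
- Commercial 3-bromo-1H-pyrrole-2,5-dione is joined to 4-(benzyloxy)phenylboronic acid by Suzuki coupling (Pd(PPh3)4, K2CO3, dioxane–water). This gives 3-[4-(benzyloxy)phenyl]-1H-pyrrole-2,5-dione F1.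
- The benzylic radical is generated from 8 with a nucleophilic dithiocarbamate photocatalyst (blue light, γ-terpinene, 2,6-lutidine, MeCN). It adds in a Giese reaction to the unsubstituted ring carbon of F1.
- The resulting aryl- and carbonyl-stabilised C3 radical takes up a hydrogen atom to give 11. The free OH and NH groups are tolerated by the radical chemistry.

Step 8.
- What may go wrong: the oxidation may be unselective. Possible side processes are hydride loss from chroman C4, oxidative coupling of the phenol, and further oxidation at the newly formed doubly activated CH2.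
- Fallback: no dehydrogenation at all. The maleimide oxidation level comes from an olefination followed by a proton shift. It sets out from diol 7 and comes back at target 14.
- MnO2 (CH2Cl2, rt) oxidises only the benzylic alcohol of 7 to (3S)-3-hydroxy-2,2-dimethylchromane-7-carbaldehyde F2.
- Suzuki coupling of commercial 3-bromo-1H-pyrrole-2,5-dione with 4-hydroxyphenylboronic acid gives 3-(4-hydroxyphenyl)-1H-pyrrole-2,5-dione F3.
- PPh3 adds to the unsubstituted ring carbon of F3 and, after a proton shift, gives the stabilised ylide 3-(4-hydroxyphenyl)-4-(triphenyl-λ5-phosphanylidene)pyrrolidine-2,5-dione F4.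
- In the same pot (THF, reflux) F4 undergoes Wittig olefination with F2. This gives (4E)-3-(4-hydroxyphenyl)-4-{[(3S)-3-hydroxy-2,2-dimethylchroman-7-yl]methylidene}pyrrolidine-2,5-dione F5.
- Et3N or DBU then moves the acidic C3–H to the exocyclic carbon through the dienolate (1,3-prototropic shift). The product is 14, in which the ring alkene is conjugated with the aryl ring and both carbonyls.

Step 5.
- What may go wrong: the carbonate base may shift the product from propargyl to allene, and the benzylic chloride may alkylate the carbinol oxygen.
- Fallback: the CH2 is made by carbonyl addition and ionic deoxygenation under acid, not by coupling under base. It sets out from diol 7 and comes back at alkyne 10.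
- Aldehyde F2, made as in the preceding fallback, is treated with lithium [4-(benzyloxy)phenyl]acetylide F6 (from 9 and n-BuLi, 2.2 equiv to allow for the free carbinol, THF, −78 °C).
- This gives (3S)-7-{3-[4-(benzyloxy)phenyl]-1-hydroxyprop-2-yn-1-yl}-2,2-dimethylchroman-3-ol F7 as both epimers.
- Ionic hydrogenation (Et3SiH, TFA, CH2Cl2, 0 °C) removes only this doubly activated hydroxyl through the propargylic cation and gives 10. No base-induced proton shift can take place in this medium.

Further compounds
F1 | step 6 | 3-[4-(benzyloxy)phenyl]-1H-pyrrole-2,5-dione | O=C1NC(=O)C(c2ccc(OCc3ccccc3)cc2)=C1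
F2 | step 8 | (3S)-3-hydroxy-2,2-dimethylchromane-7-carbaldehyde | CC1(C)Oc2cc(C=O)ccc2C[C@@H]1O
F3 | step 8 | 3-(4-hydroxyphenyl)-1H-pyrrole-2,5-dione | O=C1NC(=O)C(c2ccc(O)cc2)=C1
F4 | step 8 | 3-(4-hydroxyphenyl)-4-(triphenyl-λ5-phosphanylidene)pyrrolidine-2,5-dione | O=C1NC(=O)C(=P(c2ccccc2)(c3ccccc3)c4ccccc4)C1c5ccc(O)cc5
F5 | step 8 | (4E)-3-(4-hydroxyphenyl)-4-{[(3S)-3-hydroxy-2,2-dimethylchroman-7-yl]methylidene}pyrrolidine-2,5-dione | CC1(C)Oc2cc(/C=C3/C(=O)NC(=O)C3c4ccc(O)cc4)ccc2C[C@@H]1O
F6 | step 5 | lithium [4-(benzyloxy)phenyl]acetylide | [Li]C#Cc1ccc(OCc2ccccc2)cc1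
F7 | step 5 | (3S)-7-{3-[4-(benzyloxy)phenyl]-1-hydroxyprop-2-yn-1-yl}-2,2-dimethylchroman-3-ol | CC1(C)Oc2cc(C(O)C#Cc3ccc(OCc4ccccc4)cc3)ccc2C[C@@H]1O
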